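Start from late times, as with a step response: the gas is held, so second intermediate keeps arriving, while open intermediate draws on a finite charge and ends as product. Your hunch, that the hottest flask wins since substrate opens soonest there, reads the front of the curve, and I'd bet against it.

| flask | substrate | gas | temperature | time |
|---|---|---|---|---|
| eta | 1.0 mM | 0.065 mM (held) | 80 °C | 5.0 min |
| gamma | 1.0 mM | 0.065 mM (held) | 110 °C | 5.0 min |
| zeta | 1.0 mM | 0.065 mM (held) | 125 °C | 5.0 min |
| alpha | 1.0 mM | 0.065 mM (held) | 95 °C | 5.0 min |

- the best flask by amount of open intermediate, in percent of the substrate charged; "all alike" if 1.5 percentage points covers them all (eta / gamma / zeta / alpha / all alike)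
- amount of open intermediate at the end, in percent of the substrate charged, eta
- amount of open intermediate at the end, in percent of the substrate charged, gamma
- amount of open intermediate at the end, in percent of the substrate charged, zeta
- amount of open intermediate at the end, in percent of the substrate charged, alpha

    substrate ⇌ open intermediate (K1 = 1.0, k1 = 0.0196 s⁻¹, Ea1 = 98.0 kJ mol⁻¹, ΔH1 = 0 kJ mol⁻¹)
    partner → second intermediate (k2 = 0.0154 s⁻¹, Ea2 = 96.0 kJ mol⁻¹)
    open intermediate + second intermediate → product (k3 = 14.3 M⁻¹ s⁻¹, Ea3 = 61.0 kJ mol⁻¹)
    gas ⇌ partner, rate k4*(csat - [partner]) (k4 = 11.3 s⁻¹, csat = 0.065 mM)
    (constants at 80 °C)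

Here is my quick number, with the constants turned into times at 80 °C. Gas transfer takes 0.0885 s against 64.9 s for the loss of partner, so c(partner) sits near 0.065 mM. The opening relaxes in 25.5 s, well inside the 5.0 min run, so I let substrate and open intermediate share the unreacted pool nearly evenly, and with a step enthalpy of 0 kJ mol⁻¹ that split doesn't move with temperature.

Second intermediate then climbs as a ramp of slope 0.0601 mM min⁻¹, and the pool falls like a Gaussian in time. Its width is what I carry: 8.81 min, the burn time τ, which is 2 divided by the square root of the product of the step-to-product constant, the partner-loss constant and the saturation concentration. Hotter, with the saturation concentration held, it shrinks with the mean of the two activation energies, to 2.96 min in alpha, 1.09 min in gamma and 0.429 min in zeta.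

The ramp ignores that second intermediate is spent, so I soften the Gaussian by hand: the pool fraction is one over one plus the square of t/τ, and open intermediate is half of that. This is a choice, not a solution.

I commit to eta, with 37.8% there, 13.0% in alpha, 2.25% in gamma and 0.366% in zeta.

The forecast also names eta, with 40.7% there, 14.8% in alpha, <0.001% in gamma and 0% in zeta, and it says of gamma that “excess intermediate destroys the pool”.

The simulation gives 40.8% in eta, 14.6% in alpha, 0% in gamma and 0% in zeta, so eta is the best flask.

In eta at the end, the forward half-life of substrate, 0.59 min, is shorter than the half-life of open intermediate by the step to product, 6.0 min. Substrate stands at 42.8% beside open intermediate at 40.8%, and my eta figure lies 3 percentage points below the result.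

Now read eta at 2.0 min, with τ unchanged: t/τ is 0.227, which gives 47.5% open intermediate. That neighbour flask shows 47.1%.

(The rate constants are those of an exercise; no experiment stands behind them.)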